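The constants are invented; the result is computed.

I decided to reckon this flask by one clock, the approach of E to its ceiling, and to let the rest of the scheme serve it.

    X + J ⇌ X.J (K1 = 2600 L mol⁻¹, k1 = 6800 L mol⁻¹ s⁻¹)
    D ⇌ X.J, rate k2*(cs2 - [X.J]) while solid is left; crystals form when [X.J] > cs2 (cs2 = 0.79 mM, k2 = 27 s⁻¹)
    X.J ⇌ E (K3 = 2.8, k3 = 0.093 s⁻¹)
    G ⇌ X, rate k4*(cs4 - [X]) while solid is left; crystals form when [X] > cs4 (cs4 = 1.6 mM, k4 = 1.7 s⁻¹)
    J ⇌ Q (K5 = 0.68, k5 = 4.6 s⁻¹)

G 5.0 mM; J 6.00 mM; time 50 s

- for X.J the D are counted in
- as a solid, counted per litre of solution: G, D
- at the start none of G is in solution
- X means what is dissolved; the solid is not counted in it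
- run time (flask): 50 s

- cedar: doubling the amount of J, all else as stated
- maple: doubling the dissolution coefficient of step 2, all else as stated
- ash: doubling the dissolution coefficient of step 4, all else as stated
- larch: doubling the solubility in step 4, all else as stated

* amount of X.J and D together at 50 s, in percent of the G charged
* concentration of X in solution at 5.0 s, in percent of saturation
* the change that raises the amount of X.J and D together at 50 s, in percent of the G charged most ("none" if none brings more than 2 percentage points) (cedar / maple / ash / larch / none)
* amount of X.J and D together at 50 s, in percent of the G charged, after larch

First, did the dissolving matter for the timing? At its full rate the charge of G goes in within 1.84 s, against a run of 50 s, so I started the clock of E at zero.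

Second, what does X.J do meanwhile? The binding constant times the starting J is 16, and J stands at 1.20 equivalents, so I expected X.J to reach its solubility and D to form. Dissolved X.J then holds 15.8% of the charge, and E can climb to 2.8 times that, 44.2%. Together these need 60.0% of the charge, less than was put in, so D need not run out and X.J stays held.

Third, how far has E climbed at the reading? With X.J held, E gains at a constant rate and loses in proportion to itself. It therefore closes the gap to its ceiling with a half-life equal to ln two times the equilibrium constant over the forward constant: 20.9 s, the E clock, a pseudo-first-order relaxation. This is slower than the 5.49 s that dissolved X.J and E take by that step with nothing held. The run is 2.40 half-lives, which leaves 19.0% of the gap, so I put E at 35.8% of the charge. X.J, D and X share the remaining 64.2%. The clock and the ceiling contain neither the amount of J nor the constants that maple, ash and larch double, so I kept E where it was under each change. A gain in X.J and D together then had to come out of the share of X, and cedar adds the J that binds X, so I looked to cedar.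

The forecast gave 56.9% for y, 23.2% for sat, cedar as best and 56.9% for yb, adding “Maple, ash and larch barely change anything”.

The flask gave 56.8%, 23.2%, cedar with a gain of 6 percentage points, and 56.8% after larch. At 50.0 s E held 35.8% of the charge, so y here is a reading taken on a falling curve. The same flask left until 80 s has run 3.83 half-lives of the E clock, which puts E at 41.1%. That flask held 41.1% as E and 51.5% as X.J and D together.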